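**Plan**
1. Numbering (germacrane): carbocycle C1–C10; butenolide O–C6, C7=C11, C12=O; C13 = CH2OAc on C11, C14 = CH2OH on C10, C15 = CH3 on C4; oxygen at C2 (OAc), C4 (OH), C8 (O-angeloyl).
2. Main cut: with the C2 acetate and a C14 silyl group removed, the syn C2–O/C3H2/C4–O unit is read as a masked aldol, a 2-isoxazoline. Cutting C2–C3 together with C4–O opens the ten-membered ring to a nitrile oxide (C2) and an isopropenyl group (C3=C4, C15).
3. Enabling feature: the ring is a cis,cis-cyclodeca-1,6-diene. C8–C7–C6=C5–C4 is a rigid planar U held by the (E)-alkylidene butenolide, and C9–C10=C1–C2 is a cis alkene, so C2 and C3 are pre-folded toward each other and the bay between C4 and C8 can transmit chirality.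
4. Further cuts: O8–acyl; C8–C9 plus C2–O8 (hetero-Diels–Alder, temporary dihydropyran); C4–C5 (Stille); O–C6 (iodolactonisation); C11–C13 and C6–C7 (two couplings on a dibromoenoate made from a three-carbon acetylenic acetal).
5. Forward order of rings: butenolide (step 5); temporary dihydropyran (step 11, opened in step 12); carbocycle and temporary isoxazoline together (step 15, isoxazoline opened in step 16).
6. Stereochemistry: C8 comes from the chromium-catalysed cycloaddition, C4 is relayed from C8 in the key step, and C2 is relayed from C4 by chelate-controlled reduction. C5=C6 comes from anti bromination, anti iodolactonisation and retentive couplings; C1=C10 from the dihydropyran ring; the angelate from angelic acid.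

Key step: step 15

Assumption: the sense of induction of the chromium catalyst in step 11 is taken over from simple aldehydes. The acetal carbon of 19 is drawn as the cis (endo) isomer and is lost in step 12.

**Step 1**
Reactants: 1 3,3-diethoxyprop-1-yne
Product: 3 methyl 4,4-diethoxybut-2-ynoate, via lithium acetylide 2 (not isolated)
Conditions: n-BuLi, THF, −78 °C; then ClCO2Me, −78 °C to 0 °C
Reagents that add atoms: methyl chloroformate, COC(=O)Cl
Why: Acetylide acylation, in which the lithium acetylide is carboxylated by the chloroformate at low temperature faster than the product ynoate is attacked.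

**Step 2**
Reactants: 3 methyl 4,4-diethoxybut-2-ynoate
Product: 4 methyl (E)-2,3-dibromo-4,4-diethoxybut-2-enoate
Conditions: Br2 (1.0 equiv), CH2Cl2, 0 °C to rt, dark
Reagents that add atoms: bromine, BrBr
Why: Electrophilic anti addition of bromine to the ynoate should give the (E)-dibromide, which places the C7 bromide cis to the ester and so fixes the later cis relation of C6 and C12.

**Step 3**
Reactants: 4 methyl (E)-2,3-dibromo-4,4-diethoxybut-2-enoate; 5 ethynyltrimethylsilane
Product: 6 methyl (Z)-2-bromo-3-(diethoxymethyl)-5-(trimethylsilyl)pent-2-en-4-ynoate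
Conditions: 5 (1.0 equiv), PdCl2(PPh3)2 (3 mol %), CuI (5 mol %), Et3N, THF, rt
Reagents that add atoms: none
Why: Sonogashira coupling, site-selective for the beta C–Br bond (C7), which is the more electrophilic one in 2,3-dibromoenoates, and proceeding with retention of alkene geometry.

**Step 4**
Reactants: 6 methyl (Z)-2-bromo-3-(diethoxymethyl)-5-(trimethylsilyl)pent-2-en-4-ynoate; 7 (tributylstannyl)methanol
Product: 8 methyl (E)-3-(diethoxymethyl)-2-(hydroxymethyl)-5-(trimethylsilyl)pent-2-en-4-ynoate
Conditions: Pd(PPh3)4 (5 mol %), dioxane, 90 °C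
Reagents that add atoms: none
Why: Stille hydroxymethylation of the remaining alpha bromide installs C13 with retention and completes the stereodefined tetrasubstituted C7=C11 alkene.

**Step 5**
Reactants: 8 methyl (E)-3-(diethoxymethyl)-2-(hydroxymethyl)-5-(trimethylsilyl)pent-2-en-4-ynoate
Product: 10 (E)-4-(diethoxymethyl)-3-(hydroxymethyl)-5-(iodomethylidene)furan-2(5H)-one, via lithium enynoate 9 (not isolated)
Conditions: LiOH (2.2 equiv), THF–H2O, rt; then NaHCO3, I2, MeCN, 0 °C, dark
Reagents that add atoms: lithium hydroxide, [Li+].[OH-]; iodine, II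
Why: Saponification with concomitant protiodesilylation is followed by iodolactonisation, in which anti 5-exo-dig attack of the carboxylate on the iodine-activated terminal alkyne puts iodine trans to the ring oxygen (E); the acid is never exposed, so the acetal and the cis CH2OH cannot exchange.

**Step 6**
Reactants: 10 (E)-4-(diethoxymethyl)-3-(hydroxymethyl)-5-(iodomethylidene)furan-2(5H)-one
Product: 11 [(E)-4-(diethoxymethyl)-5-(iodomethylidene)-2-oxo-2,5-dihydrofuran-3-yl]methyl acetate
Conditions: Ac2O, pyridine, DMAP (5 mol %), CH2Cl2, 0 °C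
Reagents that add atoms: acetic anhydride, CC(=O)OC(C)=O
Why: Simple O-acetylation installs the final C13 acetate and removes the only hydroxyl that could cyclise onto C8 in the next step.

**Step 7**
Reactants: 11 [(E)-4-(diethoxymethyl)-5-(iodomethylidene)-2-oxo-2,5-dihydrofuran-3-yl]methyl acetate
Product: 12 [(E)-4-formyl-5-(iodomethylidene)-2-oxo-2,5-dihydrofuran-3-yl]methyl acetate
Conditions: TFA–H2O (9:1), CH2Cl2, 0 °C
Reagents that add atoms: water, O
Why: Acid-catalysed acetal hydrolysis of the deactivated vinylic acetal is carried out while only the acid-stable iodoalkene is present, before the acid-sensitive diene is introduced.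

**Step 8**
Reactants: 12 [(E)-4-formyl-5-(iodomethylidene)-2-oxo-2,5-dihydrofuran-3-yl]methyl acetate; 13 tributyl(prop-1-en-2-yl)stannane
Product: 14 [(E)-4-formyl-5-(2-methylprop-2-en-1-ylidene)-2-oxo-2,5-dihydrofuran-3-yl]methyl acetate
Conditions: Pd2(dba)3 (2.5 mol %), AsPh3 (10 mol %), NMP, rt
Reagents that add atoms: none
Why: Stille coupling under neutral conditions forms C4–C5 with retention, so C4 stays trans to the ring oxygen and cis to C7, and the aldehyde and acetate are tolerated.

**Step 9**
Reactants: 15 2-bromoprop-2-en-1-ol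
Product: 16 [(2-bromoprop-2-en-1-yl)oxy](tert-butyl)diphenylsilane
Conditions: TBDPSCl, imidazole, CH2Cl2, rt
Reagents that add atoms: tert-butyl(chloro)diphenylsilane, CC(C)(C)[Si](Cl)(c1ccccc1)c1ccccc1
Why: Silyl ether formation gives an acid- and fluoride-robust mask for O14, the only hydroxyl that must be free at the end.

**Step 10**
Reactants: 16 [(2-bromoprop-2-en-1-yl)oxy](tert-butyl)diphenylsilane; 17 (E)-2-(2-ethoxyethenyl)-4,4,5,5-tetramethyl-1,3,2-dioxaborolane
Product: 18 tert-butyl{[(3E)-4-ethoxy-2-methylidenebut-3-en-1-yl]oxy}diphenylsilane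
Conditions: Pd(PPh3)4 (3 mol %), K3PO4, THF–H2O, 60 °C
Reagents that add atoms: none
Why: Suzuki–Miyaura vinyl–vinyl coupling with retention should give the (E)-1-ethoxy diene that carries C2, C1, C10, C9 and C14.

**Step 11**
Reactants: 14 [(E)-4-formyl-5-(2-methylprop-2-en-1-ylidene)-2-oxo-2,5-dihydrofuran-3-yl]methyl acetate; 18 tert-butyl{[(3E)-4-ethoxy-2-methylidenebut-3-en-1-yl]oxy}diphenylsilane
Product: 19 cis-2-ethoxy-5,6-dihydro-2H-pyran with C6 (= C8, S) bearing the butenolide of 14 and C4 (= C10) bearing CH2OTBDPS
Conditions: [CrCl(L)] (5 mol %; L = dianion of (1S,2R)-1-{[3-(1-adamantyl)-2-hydroxy-5-methylbenzylidene]amino}indan-2-ol), 4 Å molecular sieves, TBME, rt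
Reagents that add atoms: none
Why: In this enantioselective hetero-Diels–Alder reaction the trivalent chromium Lewis acid binds the electron-poor aldehyde, the diene adds C9 to its Si face (sets 8S) while O8 bonds to C2, and the six-membered ring locks C9 and C2 cis on the new C1=C10 double bond.

**Step 12**
Reactants: 19 cis-2-ethoxy-dihydropyran (8S); 20 O-(tert-butyldimethylsilyl)hydroxylamine
Product: 21 (8S)-alcohol carrying the (E)-O-TBS aldoxime at C2 (C1=C10 E, C9 cis to C2)
Conditions: PPTS (10 mol %), CH2Cl2, rt
Reagents that add atoms: none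
Why: Acid-catalysed exchange of the allylic acetal for an oxime ether (oximation) opens the temporary dihydropyran, frees only O8–H and keeps the oxime oxygen masked, so that step 13 can acylate O8 alone and O8–H can never trap the later nitrile oxide.

**Step 13**
Reactants: 21 (8S)-alcohol O-TBS oxime; 22 angelic acid
Product: 23 (8S)-angelate O-TBS oxime
Conditions: 22, 2,4,6-trichlorobenzoyl chloride, Et3N, toluene, rt; then 21, 75 °C (no DMAP)
Reagents that add atoms: none
Why: Yamaguchi-type mixed-anhydride esterification without a nucleophilic catalyst is the established way to transfer an angeloyl group without Z-to-E isomerisation, and C8 keeps its configuration because its C–O bond is not broken.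

**Step 14**
Reactants: 23 (8S)-angelate O-TBS oxime
Product: 24 (8S)-angelate aldoxime
Conditions: Bu4NF (1.05 equiv), AcOH (1.1 equiv), THF, 0 °C
Reagents that add atoms: none
Why: In this fluoride desilylation the N–O–Si bond, which releases an oximate, should cleave much faster than the primary TBDPS ether, and the acetic acid buffer protects the three esters.

**Step 15**
Reactants: 24 (8S)-angelate aldoxime
Product: 26 (4R,8S)-isoxazoline-bridged germacranolide (C2=N–O–C4 bridge), via nitrile oxide 25 (not isolated)
Conditions: PhI(OAc)2 (1.2 equiv), CH2Cl2, 24 added by syringe pump to a final 1 mM, rt to 35 °C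
Reagents that add atoms: none
Why: PhI(OAc)2 dehydrogenates the aldoxime to the conjugated nitrile oxide 25, whose carbon (C2) bonds to the terminal CH2 (C3) while its oxygen bonds to C4 of the isopropenyl group in one concerted suprafacial [3+2] cycloaddition; the closest known reaction type is the intramolecular nitrile oxide–olefin cycloaddition used for macrocyclisation in its bridged mode. The ten-membered carbocycle closes in the endo mode (both alkene carbons become ring members, 10-endo) and the isoxazoline closes as the five-membered cycloadduct ring, which gives a bicyclo[7.2.1] system bridged between C2 and C4. The closure is made possible by the planar U of C8–C7–C6=C5–C4 and the cis C9–C10=C1–C2 unit, which leave only a five-atom arch to fold, and the butenolide locks C5=C6–C7=C11 s-trans so that no electrocyclic or hydrogen-shift escape is open to the triene. The single new stereocentre C4 is controlled by C8: allylic 1,3-strain in the bay between C4 and C8 keeps H8 in the lactone plane so that C9 and the dipole leave on one face, the isopropenyl group is twisted out of conjugation with C3 on that same face, and its inner face is blocked by C8, so oxygen can arrive only from the outer face, which translates 8S into 4R. Regiochemistry (oxygen to the disubstituted carbon) follows the normal preference of nitrile oxides for 1,1-disubstituted alkenes and is reinforced by the tether, since the reverse mode would need a nine-membered ring with a quaternary carbon. Chemoselectivity rests on C3=C4 being the only unhindered terminal alkene (the angelate, C5=C6 and C7=C11 are tri- or tetrasubstituted and electron-poor), and furoxan dimerisation is held back by slow addition at high dilution.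

**Step 16**
Reactants: 26 (4R,8S)-isoxazoline-bridged germacranolide
Product: 28 (4R,8S)-4-hydroxy-2-oxo enone, via hydroxy imine 27 (not isolated)
Conditions: Mo(CO)6 (1 equiv), MeCN–H2O (15:1), 75 °C
Reagents that add atoms: water, O
Why: Reductive N–O cleavage of a 2-isoxazoline by Mo(CO)6 and water, a reaction type that also serves 3-alkenyl isoxazolines, followed by hydrolysis of the imine unmasks the aldol without touching C4, and being neutral it should avoid retro-aldol cleavage, dehydration and loss of the allylic esters.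

**Step 17**
Reactants: 28 (4R,8S)-4-hydroxy-2-oxo enone
Product: 30 (2S,4R,8S)-2,4-syn diol, via diethylboron chelate 29 (not isolated)
Conditions: Et2BOMe, THF–MeOH (4:1), −78 °C; then NaBH4, −78 °C; AcOH quench, MeOH azeotrope
Reagents that add atoms: none
Why: In this Narasaka–Prasad reduction boron ties O4 and the C2 carbonyl into a six-membered chelate with the geometry of the former isoxazoline, whose concave face is covered by the butenolide across the ring, so borohydride should add 1,2 from the convex face and give the 2,4-syn diol (2S), with the ketone reacting well before the lactone at this temperature.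

**Step 18**
Reactants: 30 (2S,4R,8S)-2,4-syn diol
Product: 31 14-O-TBDPS ether of the target
Conditions: Ac2O, pyridine, DMAP (5 mol %), CH2Cl2, 0 °C
Reagents that add atoms: acetic anhydride, CC(=O)OC(C)=O
Why: This O-acetylation is selective for the secondary allylic C2 hydroxyl because the tertiary C4 hydroxyl in the bay is too hindered to be acylated under these conditions.

**Step 19**
Reactants: 31 14-O-TBDPS ether of the target
Product: 32 CNP0165707.1 (target)
Conditions: HF·pyridine, pyridine, THF, 0 °C to rt
Reagents that add atoms: none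
Why: Fluoride-mediated desilylation in a weakly acidic buffered medium frees O14 without acyl migration, ester cleavage or ionisation of the tertiary allylic alcohol.

**Compound list**
1 | 3,3-diethoxyprop-1-yne | C#CC(OCC)OCC | starting material
2 | lithium 3,3-diethoxyprop-1-yn-1-ide | [Li]C#CC(OCC)OCC | intermediate
3 | methyl 4,4-diethoxybut-2-ynoate | CCOC(OCC)C#CC(=O)OC | intermediate
4 | methyl (E)-2,3-dibromo-4,4-diethoxybut-2-enoate | COC(=O)/C(Br)=C(\Br)C(OCC)OCC | intermediate
5 | ethynyltrimethylsilane | C#C[Si](C)(C)C | starting material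
6 | methyl (Z)-2-bromo-3-(diethoxymethyl)-5-(trimethylsilyl)pent-2-en-4-ynoate | COC(=O)/C(Br)=C(\C#C[Si](C)(C)C)C(OCC)OCC | intermediate
7 | (tributylstannyl)methanol | CCCC[Sn](CCCC)(CCCC)CO | starting material
8 | methyl (E)-3-(diethoxymethyl)-2-(hydroxymethyl)-5-(trimethylsilyl)pent-2-en-4-ynoate | COC(=O)/C(CO)=C(\C#C[Si](C)(C)C)C(OCC)OCC | intermediate
9 | lithium (E)-3-(diethoxymethyl)-2-(hydroxymethyl)pent-2-en-4-ynoate | [Li+].[O-]C(=O)/C(CO)=C(\C#C)C(OCC)OCC | intermediate
10 | (E)-4-(diethoxymethyl)-3-(hydroxymethyl)-5-(iodomethylidene)furan-2(5H)-one | CCOC(OCC)C1=C(CO)C(=O)O/C1=C/I | intermediate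
11 | [(E)-4-(diethoxymethyl)-5-(iodomethylidene)-2-oxo-2,5-dihydrofuran-3-yl]methyl acetate | CCOC(OCC)C1=C(COC(C)=O)C(=O)O/C1=C/I | intermediate
12 | [(E)-4-formyl-5-(iodomethylidene)-2-oxo-2,5-dihydrofuran-3-yl]methyl acetate | O=CC1=C(COC(C)=O)C(=O)O/C1=C/I | intermediate
13 | tributyl(prop-1-en-2-yl)stannane | CCCC[Sn](CCCC)(CCCC)C(C)=C | starting material
14 | [(E)-4-formyl-5-(2-methylprop-2-en-1-ylidene)-2-oxo-2,5-dihydrofuran-3-yl]methyl acetate | O=CC1=C(COC(C)=O)C(=O)O/C1=C/C(C)=C | intermediate
15 | 2-bromoprop-2-en-1-ol | OCC(Br)=C | starting material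
16 | [(2-bromoprop-2-en-1-yl)oxy](tert-butyl)diphenylsilane | C=C(Br)CO[Si](c1ccccc1)(c1ccccc1)C(C)(C)C | intermediate
17 | (E)-2-(2-ethoxyethenyl)-4,4,5,5-tetramethyl-1,3,2-dioxaborolane | CCO/C=C/B1OC(C)(C)C(C)(C)O1 | starting material
18 | tert-butyl{[(3E)-4-ethoxy-2-methylidenebut-3-en-1-yl]oxy}diphenylsilane | CCO/C=C/C(=C)CO[Si](c1ccccc1)(c1ccccc1)C(C)(C)C | intermediate
19 | cis-2-ethoxy-4-(TBDPS-oxymethyl)-5,6-dihydro-2H-pyran bearing at C6 (= C8, S) the 3-(acetoxymethyl)-5-[(E)-2-methylallylidene]butenolid-4-yl group | CCO[C@H]1C=C(CO[Si](c3ccccc3)(c3ccccc3)C(C)(C)C)C[C@H](O1)C2=C(COC(C)=O)C(=O)O/C2=C/C(C)=C | intermediate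
20 | O-(tert-butyldimethylsilyl)hydroxylamine | NO[Si](C)(C)C(C)(C)C | starting material
21 | seco-germacranolide (8S)-alcohol, C2 as (E)-O-TBS aldoxime, C1=C10 E, C5=C6 E, O14-TBDPS, O13-acetyl | O[C@@H](C/C(CO[Si](c3ccccc3)(c3ccccc3)C(C)(C)C)=C\C=N\O[Si](C)(C)C(C)(C)C)C1=C(COC(C)=O)C(=O)O/C1=C/C(C)=C | intermediate
22 | angelic acid, (Z)-2-methylbut-2-enoic acid | C/C=C(/C)C(=O)O | starting material
23 | (8S)-angelate of 21 | C/C=C(/C)C(=O)O[C@@H](C/C(CO[Si](c3ccccc3)(c3ccccc3)C(C)(C)C)=C\C=N\O[Si](C)(C)C(C)(C)C)C1=C(COC(C)=O)C(=O)O/C1=C/C(C)=C | intermediate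
24 | (8S)-angelate free (E)-aldoxime | C/C=C(/C)C(=O)O[C@@H](C/C(CO[Si](c3ccccc3)(c3ccccc3)C(C)(C)C)=C\C=N\O)C1=C(COC(C)=O)C(=O)O/C1=C/C(C)=C | intermediate
25 | (8S)-angelate nitrile oxide (C2) | C/C=C(/C)C(=O)O[C@@H](C/C(CO[Si](c3ccccc3)(c3ccccc3)C(C)(C)C)=C\C#[N+][O-])C1=C(COC(C)=O)C(=O)O/C1=C/C(C)=C | intermediate
26 | (4R,8S)-germacranolide with a C2=N–O–C4 isoxazoline bridge, O14-TBDPS | C/C=C(/C)C(=O)O[C@H]1C/C(CO[Si](c4ccccc4)(c4ccccc4)C(C)(C)C)=C\C(=NO3)C[C@]3(C)/C=C2/OC(=O)C(COC(C)=O)=C21 | intermediate
27 | (4R,8S)-4-hydroxy-2-imine | C/C=C(/C)C(=O)O[C@H]1C/C(CO[Si](c4ccccc4)(c4ccccc4)C(C)(C)C)=C\C(=N)C[C@@](C)(O)/C=C2/OC(=O)C(COC(C)=O)=C21 | intermediate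
28 | (4R,8S)-4-hydroxy-2-oxo enone | C/C=C(/C)C(=O)O[C@H]1C/C(CO[Si](c4ccccc4)(c4ccccc4)C(C)(C)C)=C\C(=O)C[C@@](C)(O)/C=C2/OC(=O)C(COC(C)=O)=C21 | intermediate
29 | O4-diethylborinate of 28 (chelated to the C2 carbonyl) | C/C=C(/C)C(=O)O[C@H]1C/C(CO[Si](c4ccccc4)(c4ccccc4)C(C)(C)C)=C\C(=O)C[C@@](C)(OB(CC)CC)/C=C2/OC(=O)C(COC(C)=O)=C21 | intermediate
30 | (2S,4R,8S)-2,4-syn diol | C/C=C(/C)C(=O)O[C@H]1C/C(CO[Si](c4ccccc4)(c4ccccc4)C(C)(C)C)=C\[C@@H](O)C[C@@](C)(O)/C=C2/OC(=O)C(COC(C)=O)=C21 | intermediate
31 | 14-O-TBDPS ether of the target | C/C=C(/C)C(=O)O[C@H]1C/C(CO[Si](c4ccccc4)(c4ccccc4)C(C)(C)C)=C\[C@@H](OC(C)=O)C[C@@](C)(O)/C=C2/OC(=O)C(COC(C)=O)=C21 | intermediate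
32 | CNP0165707.1, (2S,4R,8S) | C/C=C(/C)C(=O)O[C@H]1C/C(CO)=C\[C@@H](OC(C)=O)C[C@@](C)(O)/C=C2/OC(=O)C(COC(C)=O)=C21 | target

Total step count: 19. Longest linear sequence: 17 (steps 1–8, then 11–19).

**Steps most likely to fail**

Step 15. Oligomerisation and furoxan formation may outrun the slow closure of the strained medium ring, or the dipole may reach the wrong face of the twisted isopropenyl group. The fallback sets out from 24 and returns at 30. It closes the same C2–C3 bond by a chromium-mediated allylation instead of a cycloaddition.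
- Transoximation of 24 with aqueous glyoxylic acid in THF frees the seco enal F1.
- Ene-type allylic chlorination of its isopropenyl group (NCS, PhSeCl 10 mol %, CH2Cl2) gives the chloromethyl enal F2.
- Intramolecular Nozaki–Hiyama–Kishi allylation (CrCl2, THF, high dilution) closes the ten-membered ring to the exomethylene alcohol F3.
- Markovnikov oxymercuration–demercuration of this most electron-rich alkene (Hg(OAc)2, THF–H2O; then Bu3SnH) installs the C4 hydroxyl and the C15 methyl, with water again arriving from the outer face of the bay, and gives 30.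

Step 11. The conjugated aldehyde is hindered by the neighbouring isopropenyl group, so it may react sluggishly, the catalyst may discriminate its faces poorly, and the diene may polymerise. The fallback sets out from 14 and 18 and returns at 21. C8 is set by ketone reduction instead of by the cycloaddition.
- An achiral Lewis acid (Eu(fod)3, 5 mol %, CH2Cl2) gives the racemic acetal F4.
- The conditions of step 12 give the racemic alcohol F5.
- Dess–Martin oxidation gives the C8 ketone F6.
- Corey–Bakshi–Shibata reduction ((R)-Me-CBS, catecholborane, toluene, −78 °C), in which the sp2 butenolide carbon acts as the large group, gives 21.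

Step 17. The tertiary O4 may form the chelate incompletely and the macrocycle may show poor facial selectivity. Conjugate reduction is also possible. The fallback sets out from 28 and returns at 30. Substrate and chelate control are replaced by reagent control: Corey–Bakshi–Shibata reduction of the enone with (R)-Me-CBS and catecholborane at −78 °C, the alkenyl side acting as the large group, delivers the 2S alcohol 1,2-selectively. This fallback makes no new compound (F0).

**Further compounds**
F1 | step 15 | seco enal ((8S)-angelate, C2 aldehyde) | C/C=C(/C)C(=O)O[C@@H](C/C(CO[Si](c3ccccc3)(c3ccccc3)C(C)(C)C)=C\C=O)C1=C(COC(C)=O)C(=O)O/C1=C/C(C)=C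
F2 | step 15 | chloromethyl enal (C3 as CH2Cl, C4=C15 methylene) | C/C=C(/C)C(=O)O[C@@H](C/C(CO[Si](c3ccccc3)(c3ccccc3)C(C)(C)C)=C\C=O)C1=C(COC(C)=O)C(=O)O/C1=C/C(CCl)=C
F3 | step 15 | exomethylene alcohol ((2S,8S)-macrocycle, C4=C15 methylene) | C/C=C(/C)C(=O)O[C@H]1C/C(CO[Si](c4ccccc4)(c4ccccc4)C(C)(C)C)=C\[C@@H](O)CC(=C)/C=C2/OC(=O)C(COC(C)=O)=C21
F4 | step 11 | racemic acetal (racemic 19) | CCOC1C=C(CO[Si](c3ccccc3)(c3ccccc3)C(C)(C)C)CC(O1)C2=C(COC(C)=O)C(=O)O/C2=C/C(C)=C
F5 | step 11 | racemic alcohol (racemic 21) | OC(C/C(CO[Si](c3ccccc3)(c3ccccc3)C(C)(C)C)=C\C=N\O[Si](C)(C)C(C)(C)C)C1=C(COC(C)=O)C(=O)O/C1=C/C(C)=C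
F6 | step 11 | C8 ketone | O=C(C/C(CO[Si](c3ccccc3)(c3ccccc3)C(C)(C)C)=C\C=N\O[Si](C)(C)C(C)(C)C)C1=C(COC(C)=O)C(=O)O/C1=C/C(C)=C
F0 | step 17 | none | none
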